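## Analysis of the target

CNP0407321.1 (28) is a resveratrol trimer, C42H32O9, in which one of the three resorcinol rings is no longer aromatic. The core is a bicyclo[3.2.1]oct-3-ene-2,8-dione, numbered here and throughout as follows: C1 is the methine between the two ketones C2 and C8, C3=C4 is the enone, C5 is the quaternary bridgehead, and C6 (4-hydroxyphenyl) and C7 (3,5-dihydroxyphenyl) form the two-carbon bridge. The bond C4–C5 is shared with a cyclopentane (C4, C5, C11, C10, C9), and the bond C9–C10 with an indane whose benzylic carbon C12 and the ring carbon C11 each carry a 4-hydroxyphenyl group. There are eight stereocentres. C9 and C10 are cis-fused; the aryl groups on C12 and C11 lie on the convex face (trans to C4 and trans to the arene bond at C10). At C5 the ketone carbon C8 is syn and C6 anti to the C11 aryl group; the aryl groups on C6 and C7 are trans, and C1 is fixed by the bridge. Sensitive groups are seven phenols, an enone, a β-diketone that cannot enolise at its bridgehead, and several benzylic hydrogens next to unsaturation. The difficulty is concentrated at C5, which is at once quaternary, a bridgehead, a ring-fusion atom and the neighbour of two aryl-bearing methines. The plan rests on one observation: once C1–C7 is cut, the ring C1–C2–C3–C4–C5–C8 is a resorcinol dearomatised at C5, that is, a 6,6-disubstituted cyclohexa-2,4-dienone. This is the ring that a vinylketene–alkoxyalkyne annulation gives when the diene terminus carries no hydrogen.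

## Retrosynthetic reasoning

28 to 27: the seven O–CH3 bonds are cut. Methyl ethers are carried from the aryl building blocks, survive every step, and are removed last. The forward step must cleave aryl ethers without touching the enedione.

27 to 26, 25 and 24: the C1–C7 bond is cut. C1 lies between two carbonyl groups and can therefore be turned into a carbene centre by diazo transfer; C7–H is benzylic and 1,5 to C1. This removes the bridge and leaves a monocyclic dienone with a free diarylethyl chain. The forward insertion must go into the C7–H bond with retention and place the C7 aryl group trans to the C6 aryl group. Dione 25 comes from enol ether 24 by cleavage of the C2–O(ethyl) bond.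

24 to 19 and 20: the bonds C8–C1, C2–C3 and C8–C5 are cut, and C3–C4 is traced back to a 1,2-shift. The six-membered ring is thereby reduced to a diazomethyl ketone on C4 and the two-carbon alkyne 20. No other cut removes the ring and the quaternary centre together. The forward reaction must form C8–C5 at a fully substituted alkene carbon and choose the face of C5 syn to the C11 aryl group.

19 to 17 and 16: the bond between C4 and the acyl carbon is cut. The acid 17 is the carbonylation product of vinyl triflate 16, and one-carbon extension of the acid gives the diazomethyl ketone. The position of the double bond (C4=C5) is decided at the triflate stage.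

16 to 14 and 10: the C6–aryl bond is cut. Conjugate addition of 10 to the exocyclic enone 14 creates C6 and at the same time gives the enolate with its double bond only between C4 and C5, which is trapped as 16. The forward step must choose one face of C6; the neighbouring C11 aryl group is the control element.

14 to 12, and 12 to 9, 10 and 2: the C11–aryl bond and the C5–C6 bond are cut. Conjugate addition of 10 to enone 9 sets C11 from the convex face, and the resulting enolate is joined to aldehyde 2; loss of water gives 14.

9 to 7, and 7 to 3, 4 and 5: the C12–arene bond (Friedel–Crafts), the C9–C12 bond (aldol) and the C10–aryl bond (conjugate addition) are cut. This leads back to the commercial enantiopure enone 3, whose silyloxy-bearing carbon directs the entry of 4 and is then lost as the C5=C11 double bond of 9. All later stereocentres are relayed from C10.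

2 to 1: the aldehyde is the partial reduction product of the commercial ester 1.

## Alternatives that were turned down

Alternative 1: The C5–C6 bond is disconnected and the quaternary carbon is made by a 1,2-shift. In the forward direction a Lewis acid would open an epoxide spanning C4–C5 at C5. The benzylic ring carbon C6 of a cyclobutanol whose carbinol carbon is C8 would then migrate to C5, turning the four-membered ring into the cyclopentanone C1–C7–C6–C5–C8; the product is the spiro hydroxy ketone A1.
- For it: the shift is stereospecific (C6 arrives anti to the departing oxygen), the better-stabilised benzylic carbon migrates, and the trans C6/C7 diaryl unit could be set beforehand in the small ring.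
- Against it: a cationic centre develops next to C11 in a molecule with five electron-rich arenes, so hydride shift, aryl participation and Friedel–Crafts capture compete. The epoxide must be delivered to the face that carries the C11 aryl group. A1 still lacks C2 and C3, so the enone bridge from C1 to C4 must be built afterwards on a congested core, including a ring closure to a strained bridged system.
- Comparison: on the configuration of C5 this route is at least as strong as the chosen one, because migration geometry and not steric preference decides it. The chosen strategy offers instead the whole six-membered ring with its oxygen pattern in the same step, and a four-step end game.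

Alternative 2: The bonds C9–C10 and C12–arene are cut, so that the cyclopentane and the indane are closed last on a finished bicyclooctenedione. In the forward direction a visible-light photoredox catalyst would reduce a benzylic C10–Br bond. The C10 radical adds 5-exo to a styryl group on C4 (C9–C10 bond); the C12 radical is oxidised to the cation, which alkylates the neighbouring dimethoxyarene. The product is A2, the same compound as 27.
- For it: two rings, two C–C bonds and three stereocentres (C9, C10, C12) in one mild operation, one step before the target, with a convergent build-up.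
- Against it: the substrate must already contain C5 with all four carbon substituents, together with C6, C7 and C11, so the hardest part of the molecule is moved into the substrate and not solved. The C10 radical is planar, so C9, C10 and C12 must all be controlled by the substrate in one cascade. The cross-conjugated enone offers the radical a second acceptor position, and a secondary benzylic bromide next to a quaternary carbon eliminates easily.
- Comparison: on convergence and on the length of the end game this alternative is stronger. The chosen strategy offers a direct solution to C5 and to the dearomatised ring, which this alternative presupposes.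

Alternative 3: The same photochemical Wolff rearrangement and alkoxyalkyne annulation is used, but the aromatic resorcinol ring of the indane is disconnected. In the forward direction a vinylketene adds the alkoxyalkyne 20; 4π opening, 6π closure and tautomerisation give an arene. The product is A3, an indane-fused cyclopentanone whose new ring carries one free phenol and one ethyl ether.
- For it: this is the normal and best-precedented course of the annulation (aromatisation drives it), no stereocentre is formed in the step, and the two oxygens come out differentiated.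
- Against it: the ring it makes is an ordinary 3,5-dioxygenated arene that is available as a building block (4 in the chosen route). The oxygen differentiation is of no use because all phenols of 28 are free. A3 is far from the target: the dearomatised ring, C5, C6, C7 and the bridge all remain.
- Comparison: as a reaction it is safer than the chosen key step. As a strategy it spends the annulation where it is least needed, whereas the chosen plan applies it at the one place where stopping before aromatisation is exactly the required outcome.

Key step: step 9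

Remark on the chemistry: a secondary benzylic organometallic reagent would not hold its configuration, so C6 is created on the ring by conjugate addition and not by cross-coupling of a preformed chiral chain. Dione 25 is drawn as the diketone and will exist partly as an enol. CIP descriptors are given for compounds 3–19; for 21–27 the configuration is stated in words and fixed by the SMILES strings.

## Route

Step 1
Reactants: 1 methyl 2-(3,5-dimethoxyphenyl)acetate
Product: 2 2-(3,5-dimethoxyphenyl)acetaldehyde
Conditions: i-Bu2AlH (1.05 equiv), CH2Cl2, −78 °C; aq. KNaC4H4O6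
Reagents that add atoms: none
Why: Partial reduction of an ester by a dialkylaluminium hydride stops at the aluminium hemiacetal at −78 °C, which gives the aldehyde on work-up; the aldehyde is used at once because arylacetaldehydes self-condense.

Step 2
Reactants: 3 (R)-4-[(tert-butyldimethylsilyl)oxy]cyclopent-2-en-1-one; 4 (3,5-dimethoxyphenyl)magnesium chloride; 5 4-methoxybenzaldehyde
Product: 7 (2S,3S,4R)-4-[(tert-butyldimethylsilyl)oxy]-3-(3,5-dimethoxyphenyl)-2-[hydroxy(4-methoxyphenyl)methyl]cyclopentan-1-one (both carbinol epimers), via chloromagnesium enolate 6 (not isolated)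
Conditions: 4 (1.3 equiv), CuBr·SMe2 (10 mol %), THF, −78 °C; then 5, −78 °C; aq. NH4Cl
Reagents that add atoms: none
Why: Copper-catalysed conjugate addition of the aryl Grignard reagent to a 4-silyloxycyclopentenone takes place anti to the silyl ether and sets C10; the enolate, formed only toward C9, is trapped by the aldehyde (conjugate addition–aldol three-component coupling). The configurations at C9 and at the carbinol carbon do not matter because both are reset in step 3.

Step 3
Reactants: 7 the aldol adduct
Product: 9 (3aS,8R,8aR)-5,7-dimethoxy-8-(4-methoxyphenyl)-8,8a-dihydrocyclopenta[a]inden-1(3aH)-one, via tricyclic silyloxy ketone 8 (not isolated)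
Conditions: CF3CO2H, CH2Cl2, 0 → 23 °C
Reagents that add atoms: none
Why: Acid ionises the 4-methoxybenzylic alcohol, and the cation at C12 is attacked by the ortho carbon of the 3,5-dimethoxyphenyl ring (intramolecular Friedel–Crafts alkylation). Only the cis-fused indane can form, so C9 epimerises through the enol, and the C12 aryl group takes the convex face, trans to C4. Acid-promoted β-elimination of the silanol from 8 then gives the enone.

Step 4
Reactants: 9 the tricyclic enone; 10 (4-methoxyphenyl)magnesium bromide; 2 2-(3,5-dimethoxyphenyl)acetaldehyde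
Product: 12 (2S,3S,3aS,8R,8aR)-2-[2-(3,5-dimethoxyphenyl)-1-hydroxyethyl]-5,7-dimethoxy-3,8-bis(4-methoxyphenyl)-3,3a,8,8a-tetrahydrocyclopenta[a]inden-1(2H)-one (both carbinol epimers), via bromomagnesium enolate 11 (not isolated)
Conditions: 10 (1.5 equiv), CuBr·SMe2 (10 mol %), THF, −78 °C; then 2, −78 °C; aq. NH4Cl
Reagents that add atoms: none
Why: The aryl copper species adds to C11 from the convex face, anti to the arene bond at C10, which gives the trans relationship of the target; the C4–C5 enolate then adds to the aldehyde (conjugate addition–aldol). The enone is consumed at −78 °C before base can move its double bond toward C10.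

Step 5
Reactants: 12 the aldol adduct
Product: 14 (2E,3R,3aS,8R,8aR)-2-[2-(3,5-dimethoxyphenyl)ethylidene]-5,7-dimethoxy-3,8-bis(4-methoxyphenyl)-3,3a,8,8a-tetrahydrocyclopenta[a]inden-1(2H)-one, via methanesulfonate 13 (not isolated)
Conditions: MeSO2Cl, Et3N, DMAP (cat.), CH2Cl2, 0 → 23 °C
Reagents that add atoms: none
Why: Mesylation and E1cB elimination through the C5 enolate give the conjugated exocyclic enone; the E isomer is expected because the benzylic CH2 group avoids the carbonyl oxygen. Short exposure to a weak amine base should keep the double bond from moving into conjugation with the arene.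

Step 6
Reactants: 14 the (E)-alkylidene ketone; 10 (4-methoxyphenyl)magnesium bromide
Product: 16 (3R,3aS,8R,8aR)-2-[(1S)-2-(3,5-dimethoxyphenyl)-1-(4-methoxyphenyl)ethyl]-5,7-dimethoxy-3,8-bis(4-methoxyphenyl)-3,3a,8,8a-tetrahydrocyclopenta[a]inden-1-yl trifluoromethanesulfonate, via bromomagnesium enolate 15 (not isolated)
Conditions: 10 (2 equiv), CuBr·SMe2 (20 mol %), THF, −78 → −30 °C; then Comins' reagent, −78 → 0 °C; aq. NH4Cl
Reagents that add atoms: Comins' reagent, N-(5-chloropyridin-2-yl)-1,1,1-trifluoro-N-(trifluoromethylsulfonyl)methanesulfonamide, SMILES Clc1ccc(nc1)N(S(=O)(=O)C(F)(F)F)S(=O)(=O)C(F)(F)F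
Why: The exocyclic enone is held s-cis, and 1,3-allylic strain between the alkylidene CH2 group and C11 turns the C11 aryl group pseudo-axial so that it covers one face of C6. The aryl copper species should therefore attack the other face, which with the E alkene gives (S)-C6. The enolate has its double bond only between C4 and C5 and is O-sulfonylated (conjugate addition–enolate triflation).

Step 7
Reactants: 16 the vinyl triflate
Product: 17 (3R,3aR,8R,8aR)-2-[(1S)-2-(3,5-dimethoxyphenyl)-1-(4-methoxyphenyl)ethyl]-5,7-dimethoxy-3,8-bis(4-methoxyphenyl)-3,3a,8,8a-tetrahydrocyclopenta[a]indene-1-carboxylic acid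
Conditions: CO (1 atm), Pd(OAc)2 (5 mol %), dppp (10 mol %), KOAc, DMF–H2O, 60 °C; then 1 M HCl
Reagents that add atoms: carbon monoxide, SMILES [C-]#[O+]; water, SMILES O
Why: Oxidative addition of the vinyl triflate to zerovalent palladium, CO insertion and hydrolysis of the acyl palladium species give the acid (palladium-catalysed hydroxycarbonylation). The weakly basic medium leaves the benzylic stereocentres at C6 and C11 untouched.

Step 8
Reactants: 17 the carboxylic acid
Product: 19 2-diazo-1-{(3R,3aR,8R,8aR)-2-[(1S)-2-(3,5-dimethoxyphenyl)-1-(4-methoxyphenyl)ethyl]-5,7-dimethoxy-3,8-bis(4-methoxyphenyl)-3,3a,8,8a-tetrahydrocyclopenta[a]inden-1-yl}ethan-1-one, via acid chloride 18 (not isolated)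
Conditions: (COCl)2, DMF (cat.), CH2Cl2, 0 → 23 °C; evaporate; CH2N2 (excess), Et2O, 0 °C
Reagents that add atoms: diazomethane, SMILES C=[N+]=[N-]
Why: Acylation of diazomethane by the acid chloride (Arndt–Eistert-type diazo ketone synthesis), with the excess reagent taking up HCl. No amine base is present, so no ketene forms by γ-deprotonation, and dipolar cycloaddition to the hindered tetrasubstituted alkene should be slow.

Step 9
Reactants: 19 the diazomethyl ketone; 20 ethoxyacetylene
Product: 24 3-ethoxycyclohexa-2,4-dienone with quaternary C5 fused across C4–C5 to the tetrahydrocyclopenta[a]indene (C8 syn and C6 anti to the C11 aryl group; other stereocentres as in 19), via vinylketene 21 (not isolated), via vinylcyclobutenone 22 (not isolated), via dienylketene 23 (not isolated)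
Conditions: 20 (5 equiv), hν (medium-pressure Hg lamp, Pyrex filter, λ > 300 nm), ClCH2CH2Cl, 23 °C; then 80 °C, dark
Reagents that add atoms: none
Why: Irradiation expels N2 and the alkenyl carbon C4 shifts from the carbonyl carbon to the former diazo carbon (Wolff rearrangement), so that in vinylketene 21 C3 is bonded to C4 and C8 is the ketene carbon. The ketene adds 20 in a (2+2) cycloaddition whose regiochemistry follows the polarisation of the alkoxyalkyne: the unsubstituted carbon C1 bonds to C8 and the oxygen-bearing carbon C2 to C3, giving 22. On heating, 22 opens reversibly (4π electrocyclic) to dienylketene 23, and the isomer with C4 cis to C1 is drained by a thermal, disrotatory 6π electrocyclisation that closes the ring C1–C2–C3–C4–C5–C8 by bonding C8 to the fully substituted carbon C5. This is the second-generation Danheiser benzannulation; because C5 bears no hydrogen it ends at the 2,4-cyclohexadienone, the known outcome for a disubstituted diene terminus. The only new stereocentre is C5, and since C4=C5 lies in the cyclopentene the choice is the face of C5 that C8 approaches. Approach from the convex face moves the bulky diarylethyl group to the side away from the C11 aryl group, whereas the other approach would press that group against the C11 aryl; the small planar acyl terminus is therefore expected to end syn to the C11 aryl, as required. The ring keeps C3, C4 and C5 in the cisoid arrangement needed for closure at a hindered terminus, and the thermal stage is run in the dark so that the dienone is not re-opened photochemically.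

Step 10
Reactants: 24 the ethoxy dienone
Product: 25 6,6-disubstituted cyclohex-4-ene-1,3-dione (C2 and C8 ketones; C1 methylene; stereocentres as in 24)
Conditions: 1 M HCl, THF, 23 °C
Reagents that add atoms: water, SMILES O
Why: Acid hydrolysis of the vinylogous ester; C5 is quaternary, so neither tautomerisation to a phenol nor an aromatising dienone–phenol shift can follow.

Step 11
Reactants: 25 the dione
Product: 26 2-diazo derivative of 25 (diazo group on C1)
Conditions: 4-AcNHC6H4SO2N3, Et3N, MeCN, 0 → 23 °C
Reagents that add atoms: 4-acetamidobenzenesulfonyl azide, SMILES CC(=O)Nc1ccc(cc1)S(=O)(=O)N=[N+]=[N-]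
Why: Regitz diazo transfer to the only doubly activated methylene, C1, of the cyclic 1,3-dione.

Step 12
Reactants: 26 the diazo dione
Product: 27 heptamethyl ether of 28
Conditions: Rh2(NHCOCH3)4 (2 mol %), ClCH2CH2Cl, 80 °C
Reagents that add atoms: none
Why: The dirhodium carbenoid at C1 inserts into the benzylic C7–H bond, which is 1,5 to it, closing the five-membered ring C1–C8–C5–C6–C7 (dirhodium-carbenoid C–H insertion, concerted and with retention). The 3,5-dimethoxyphenyl group should take the position trans to the C6 aryl group in the chair-like transition state, and C1 is fixed by the bridge. The electron-rich acetamidate ligands temper the carbenoid and favour C–H insertion over attack on the arenes.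

Step 13
Reactants: 27 the heptamethyl ether
Product: 28 CNP0407321.1
Conditions: BBr3 (14 equiv), CH2Cl2, −78 → 23 °C; then H2O
Reagents that add atoms: none
Why: BBr3 cleaves all seven aryl methyl ethers (Lewis acid ether cleavage); the bridgehead C1–H cannot enolise, so the β-diketone stereocentre is not at risk.

## Compound list

1 | methyl 2-(3,5-dimethoxyphenyl)acetate | COC(=O)Cc1cc(OC)cc(OC)c1 | starting material
2 | 2-(3,5-dimethoxyphenyl)acetaldehyde | O=CCc1cc(OC)cc(OC)c1 | intermediate
3 | (R)-4-[(tert-butyldimethylsilyl)oxy]cyclopent-2-en-1-one | O=C1C=C[C@H](O[Si](C)(C)C(C)(C)C)C1 | starting material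
4 | (3,5-dimethoxyphenyl)magnesium chloride | COc1cc(OC)cc([Mg]Cl)c1 | starting material
5 | 4-methoxybenzaldehyde | COc1ccc(C=O)cc1 | starting material
6 | chloromagnesium enolate (C4–C9) of (3S,4R)-4-[(tert-butyldimethylsilyl)oxy]-3-(3,5-dimethoxyphenyl)cyclopentanone | Cl[Mg]OC1=C[C@@H](c2cc(OC)cc(OC)c2)[C@H](O[Si](C)(C)C(C)(C)C)C1 | intermediate
7 | (2S,3S,4R)-4-[(tert-butyldimethylsilyl)oxy]-3-(3,5-dimethoxyphenyl)-2-[hydroxy(4-methoxyphenyl)methyl]cyclopentan-1-one, both carbinol epimers | O=C1C[C@@H](O[Si](C)(C)C(C)(C)C)[C@H](c2cc(OC)cc(OC)c2)[C@H]1C(O)c1ccc(OC)cc1 | intermediate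
8 | (3R,3aS,8R,8aS)-3-[(tert-butyldimethylsilyl)oxy]-5,7-dimethoxy-8-(4-methoxyphenyl)-3,3a,8,8a-tetrahydrocyclopenta[a]inden-1(2H)-one | O=C1C[C@@H](O[Si](C)(C)C(C)(C)C)[C@@H]3c4cc(OC)cc(OC)c4[C@@H](c2ccc(OC)cc2)[C@H]13 | intermediate
9 | (3aS,8R,8aR)-5,7-dimethoxy-8-(4-methoxyphenyl)-8,8a-dihydrocyclopenta[a]inden-1(3aH)-one | O=C1C=C[C@@H]3c4cc(OC)cc(OC)c4[C@@H](c2ccc(OC)cc2)[C@H]13 | intermediate
10 | (4-methoxyphenyl)magnesium bromide | COc1ccc([Mg]Br)cc1 | starting material
11 | bromomagnesium enolate (C4–C5) formed from 9 by 1,4-addition, C11 aryl trans to the arene bond at C10 | Br[Mg]OC1=C[C@@H](c2ccc(OC)cc2)[C@@H]3c4cc(OC)cc(OC)c4[C@@H](c2ccc(OC)cc2)[C@H]13 | intermediate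
12 | (2S,3S,3aS,8R,8aR)-2-[2-(3,5-dimethoxyphenyl)-1-hydroxyethyl]-5,7-dimethoxy-3,8-bis(4-methoxyphenyl)-3,3a,8,8a-tetrahydrocyclopenta[a]inden-1(2H)-one, both carbinol epimers | O=C1[C@H](C(O)Cc2cc(OC)cc(OC)c2)[C@@H](c2ccc(OC)cc2)[C@@H]3c4cc(OC)cc(OC)c4[C@@H](c2ccc(OC)cc2)[C@H]13 | intermediate
13 | methanesulfonate of 12 | O=C1[C@H](C(OS(C)(=O)=O)Cc2cc(OC)cc(OC)c2)[C@@H](c2ccc(OC)cc2)[C@@H]3c4cc(OC)cc(OC)c4[C@@H](c2ccc(OC)cc2)[C@H]13 | intermediate
14 | (2E,3R,3aS,8R,8aR)-2-[2-(3,5-dimethoxyphenyl)ethylidene]-5,7-dimethoxy-3,8-bis(4-methoxyphenyl)-3,3a,8,8a-tetrahydrocyclopenta[a]inden-1(2H)-one | O=C1/C(=C/Cc2cc(OC)cc(OC)c2)[C@@H](c2ccc(OC)cc2)[C@@H]3c4cc(OC)cc(OC)c4[C@@H](c2ccc(OC)cc2)[C@H]13 | intermediate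
15 | bromomagnesium enolate (C4–C5) formed from 14 by 1,4-addition, (S) at C6 | Br[Mg]OC1=C([C@@H](Cc2cc(OC)cc(OC)c2)c2ccc(OC)cc2)[C@@H](c2ccc(OC)cc2)[C@@H]3c4cc(OC)cc(OC)c4[C@@H](c2ccc(OC)cc2)[C@H]13 | intermediate
16 | (3R,3aS,8R,8aR)-2-[(1S)-2-(3,5-dimethoxyphenyl)-1-(4-methoxyphenyl)ethyl]-5,7-dimethoxy-3,8-bis(4-methoxyphenyl)-3,3a,8,8a-tetrahydrocyclopenta[a]inden-1-yl trifluoromethanesulfonate | O=S(=O)(OC1=C([C@@H](Cc2cc(OC)cc(OC)c2)c2ccc(OC)cc2)[C@@H](c2ccc(OC)cc2)[C@@H]3c4cc(OC)cc(OC)c4[C@@H](c2ccc(OC)cc2)[C@H]13)C(F)(F)F | intermediate
17 | (3R,3aR,8R,8aR)-2-[(1S)-2-(3,5-dimethoxyphenyl)-1-(4-methoxyphenyl)ethyl]-5,7-dimethoxy-3,8-bis(4-methoxyphenyl)-3,3a,8,8a-tetrahydrocyclopenta[a]indene-1-carboxylic acid | OC(=O)C1=C([C@@H](Cc2cc(OC)cc(OC)c2)c2ccc(OC)cc2)[C@@H](c2ccc(OC)cc2)[C@@H]3c4cc(OC)cc(OC)c4[C@@H](c2ccc(OC)cc2)[C@H]13 | intermediate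
18 | acid chloride of 17 | ClC(=O)C1=C([C@@H](Cc2cc(OC)cc(OC)c2)c2ccc(OC)cc2)[C@@H](c2ccc(OC)cc2)[C@@H]3c4cc(OC)cc(OC)c4[C@@H](c2ccc(OC)cc2)[C@H]13 | intermediate
19 | 2-diazo-1-{(3R,3aR,8R,8aR)-2-[(1S)-2-(3,5-dimethoxyphenyl)-1-(4-methoxyphenyl)ethyl]-5,7-dimethoxy-3,8-bis(4-methoxyphenyl)-3,3a,8,8a-tetrahydrocyclopenta[a]inden-1-yl}ethan-1-one | [N-]=[N+]=CC(=O)C1=C([C@@H](Cc2cc(OC)cc(OC)c2)c2ccc(OC)cc2)[C@@H](c2ccc(OC)cc2)[C@@H]3c4cc(OC)cc(OC)c4[C@@H](c2ccc(OC)cc2)[C@H]13 | intermediate
20 | ethoxyacetylene (ethoxyethyne) | C#COCC | starting material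
21 | vinylketene formed from 19: ethenone on C4 of the cyclopenta[a]indene, stereocentres as in 19 | O=C=CC1=C([C@@H](Cc2cc(OC)cc(OC)c2)c2ccc(OC)cc2)[C@@H](c2ccc(OC)cc2)[C@@H]3c4cc(OC)cc(OC)c4[C@@H](c2ccc(OC)cc2)[C@H]13 | intermediate
22 | 3-ethoxycyclobut-2-en-1-one carrying the cyclopenta[a]indenyl group on its sp3 ring carbon (C3), both epimers at C3 | CCOC1=CC(=O)C1C2=C([C@@H](Cc3cc(OC)cc(OC)c3)c3ccc(OC)cc3)[C@@H](c3ccc(OC)cc3)[C@@H]3c4cc(OC)cc(OC)c4[C@@H](c4ccc(OC)cc4)[C@H]23 | intermediate
23 | dienylketene O=C8=C1H–C2(OEt)=C3H–C4 with C4 cis to C1 across C2=C3, stereocentres as in 19 | O=C=C/C(OCC)=C\C1=C([C@@H](Cc2cc(OC)cc(OC)c2)c2ccc(OC)cc2)[C@@H](c2ccc(OC)cc2)[C@@H]3c4cc(OC)cc(OC)c4[C@@H](c2ccc(OC)cc2)[C@H]13 | intermediate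
24 | 3-ethoxycyclohexa-2,4-dienone with quaternary C5 (C8 syn, C6 anti to the C11 aryl group) fused across C4–C5 to the tetrahydrocyclopenta[a]indene | CCOC1=CC(=O)[C@@]2([C@@H](Cc3cc(OC)cc(OC)c3)c3ccc(OC)cc3)[C@@H](c3ccc(OC)cc3)[C@@H]3c4cc(OC)cc(OC)c4[C@@H](c4ccc(OC)cc4)[C@@H]3C2=C1 | intermediate
25 | 6,6-disubstituted cyclohex-4-ene-1,3-dione from hydrolysis of 24, drawn as the diketone | O=C1CC(=O)[C@@]2([C@@H](Cc3cc(OC)cc(OC)c3)c3ccc(OC)cc3)[C@@H](c3ccc(OC)cc3)[C@@H]3c4cc(OC)cc(OC)c4[C@@H](c4ccc(OC)cc4)[C@@H]3C2=C1 | intermediate
26 | 2-diazo derivative of 25 (diazo on C1) | O=C1C(=[N+]=[N-])C(=O)[C@@]2([C@@H](Cc3cc(OC)cc(OC)c3)c3ccc(OC)cc3)[C@@H](c3ccc(OC)cc3)[C@@H]3c4cc(OC)cc(OC)c4[C@@H](c4ccc(OC)cc4)[C@@H]3C2=C1 | intermediate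
27 | heptamethyl ether of 28 | O=C1C=C2[C@H]3[C@H](c4ccc(OC)cc4)c4c(OC)cc(OC)cc4[C@H]3[C@H](c3ccc(OC)cc3)[C@]23C(=O)[C@H]1[C@H](c1cc(OC)cc(OC)c1)[C@H]3c1ccc(OC)cc1 | intermediate
28 | CNP0407321.1 | O=C1C=C2[C@H]3[C@H](c4ccc(O)cc4)c4c(O)cc(O)cc4[C@H]3[C@H](c3ccc(O)cc3)[C@]23C(=O)[C@H]1[C@H](c1cc(O)cc(O)c1)[C@H]3c1ccc(O)cc1 | target

## Step count and least certain steps

Total: 13 steps. Longest linear sequence: 12 steps (steps 2–13, from 3 to 28); step 1 is a one-step branch.

Step 9 (key step). Three things may go wrong:
- Closure at the tetrasubstituted terminus may be slow, so that the ketene is lost to dimerisation or to traces of water.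
- Facial selectivity at C5 may be poor, because the convex-face preference and the neighbouring C11 aryl group pull in opposite directions for the incoming carbon.
- Secondary photochemistry may intervene, since the anisole chromophores filter the light and the product dienone can itself be ring-opened by light.

The fallback generates the same vinylketene thermally and without light. It sets out from 19: AgO2CPh and Et3N in THF–H2O (silver-promoted Wolff rearrangement with capture by water) give the homologous [cyclopenta[a]inden-1-yl]acetic acid F1. (COCl)2 with catalytic DMF gives its acid chloride F2. Slow addition of Et3N to F2 and 20 in toluene at 80 °C gives 21 by dehydrochlorination, which passes through 22 and 23 and comes back to the route at 24.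

Step 6. The conjugate addition may show poor facial selectivity at C6 if the C11 aryl group does not shield one face as the allylic-strain argument predicts, or the hindered magnesium enolate may be sulfonylated incompletely. The fallback replaces substrate control by catalyst control. It sets out from 14: [Rh(OH)(binap)]2 with the matched enantiomer of BINAP and (4-MeOC6H4)Ti(OCHMe2)3 in THF, then Me3SiCl, give the trimethylsilyl enol ether F3 (Hayashi–Miyaura-type addition with enolate trapping). MeLi in THF releases the lithium enolate, which Comins' reagent converts to 16.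

Step 4. The enolate may deprotonate the acidic arylacetaldehyde instead of adding to it, and retro-aldol loss may occur on warming. The fallback changes from a basic enolate to a Lewis-acid aldol. It sets out from 9: the conjugate addition of 10 (CuBr·SMe2) is run in the presence of Me3SiCl to give the trimethylsilyl enol ether F4, and a Mukaiyama aldol addition of F4 to 2 with BF3·OEt2 in CH2Cl2 at −78 °C comes back at 12.

Step 12. The very electrophilic carbenoid may add to the π system of the C6 or C7 aryl ring (cyclopropanation with ring expansion, or aromatic substitution) or be captured by a methoxy oxygen faster than it inserts into C7–H. The fallback changes the carbene source and the metal. It sets out from 25: PhI(OAc)2 and KOH in MeOH at 0 °C give the phenyliodonium ylide F5, and Cu(acac)2 (5 mol %) in CH2Cl2 at 40 °C transfers the carbene as a less electrophilic copper carbenoid and comes back at 27.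

## Further compounds

F1 | step 9 | 2-{(3R,3aR,8R,8aR)-2-[(1S)-2-(3,5-dimethoxyphenyl)-1-(4-methoxyphenyl)ethyl]-5,7-dimethoxy-3,8-bis(4-methoxyphenyl)-3,3a,8,8a-tetrahydrocyclopenta[a]inden-1-yl}acetic acid | OC(=O)CC1=C([C@@H](Cc2cc(OC)cc(OC)c2)c2ccc(OC)cc2)[C@@H](c2ccc(OC)cc2)[C@@H]3c4cc(OC)cc(OC)c4[C@@H](c2ccc(OC)cc2)[C@H]13
F2 | step 9 | acid chloride of F1 | ClC(=O)CC1=C([C@@H](Cc2cc(OC)cc(OC)c2)c2ccc(OC)cc2)[C@@H](c2ccc(OC)cc2)[C@@H]3c4cc(OC)cc(OC)c4[C@@H](c2ccc(OC)cc2)[C@H]13
F3 | step 6 | trimethylsilyl enol ether (C4–C5) of the conjugate adduct of 14, (S) at C6 | C[Si](C)(C)OC1=C([C@@H](Cc2cc(OC)cc(OC)c2)c2ccc(OC)cc2)[C@@H](c2ccc(OC)cc2)[C@@H]3c4cc(OC)cc(OC)c4[C@@H](c2ccc(OC)cc2)[C@H]13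
F4 | step 4 | trimethylsilyl enol ether (C4–C5) of the conjugate adduct of 9 | C[Si](C)(C)OC1=C[C@@H](c2ccc(OC)cc2)[C@@H]3c4cc(OC)cc(OC)c4[C@@H](c2ccc(OC)cc2)[C@H]13
F5 | step 12 | phenyliodonium ylide of 25 at C1 | O=C1[C-]([I+]c5ccccc5)C(=O)[C@@]2([C@@H](Cc3cc(OC)cc(OC)c3)c3ccc(OC)cc3)[C@@H](c3ccc(OC)cc3)[C@@H]3c4cc(OC)cc(OC)c4[C@@H](c4ccc(OC)cc4)[C@@H]3C2=C1
A1 | alternative 1 | spiro β-hydroxy cyclopentanone (C5 spiro centre, C8 ketone, C4 carbinol) | O=C1C[C@H](c2cc(OC)cc(OC)c2)[C@@H](c2ccc(OC)cc2)[C@]12[C@H](O)[C@H]7[C@H](c3ccc(OC)cc3)c3c(OC)cc(OC)cc3[C@H]7[C@@H]2c1ccc(OC)cc1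
A2 | alternative 2 | heptamethyl ether of the target (identical with 27) | O=C1C=C2[C@H]3[C@H](c4ccc(OC)cc4)c4c(OC)cc(OC)cc4[C@H]3[C@H](c3ccc(OC)cc3)[C@]23C(=O)[C@H]1[C@H](c1cc(OC)cc(OC)c1)[C@H]3c1ccc(OC)cc1
A3 | alternative 3 | indane-fused cyclopentanone with a free phenol and an ethyl ether on the new resorcinol ring | Oc1cc(OCC)cc2c1[C@@H](c4ccc(OC)cc4)[C@@H]3C(=O)C[C@@H](c4ccc(OC)cc4)[C@H]23
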